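The ratio I carry is the time in the vessel over the mean life of ring against over-reaction, which is that step's rate constant times the time: N = 1.40.

    substrate ⇌ ring (K1 = 1.5, k1 = 0.027 /h)
    2 substrate → open dimer (k2 = 0.23 /M/h)
    ring → over-reaction product (k3 = 0.035 /h)

- south: substrate 0.034 M; time 40 h; a closed flask charged with all of it at once and left for 40 h
- east: substrate 0.034 M; a single well-mixed tank run continuously and read at steady state, 40 h in it on average

1. the set-up with the highest share of ring in all that became ring or open dimer or over-reaction product, at the outlet or at the end ("none" if the first two lie within 2 percentage points) (south / east / none)
2. share of ring in all that became ring or open dimer or over-reaction product, at the outlet or at the end, south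
3. share of ring in all that became ring or open dimer or over-reaction product, at the outlet or at the end, east

- percentages count the substrate that a species holds: one open dimer counts as two
- where a step has two of a species, its rate is k times that concentration squared, and two are used at each turn
- the stated concentrations are those of everything mixed, before any reaction; amounts are the same in each set-up
- run time (south): 40 h

In the tank the balance is exact: c(over-reaction product) stands at N times c(ring), so ring holds 41.7 % of ring plus product. But N is not enough, for dimer takes a part too. At the charge, the dimer step's substrate loss over the ring step's forward rate is S = 0.579, a selectivity factor. The tank runs at its own level. Its balances give c(ring) = 0.346 c(substrate) and c(substrate) = 0.0160 M, which is below the charge, and so a share of 30.8 %.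

In the flask I take the plain chain, with substrate falling at the ring constant and ring lost at the over-reaction constant. Ring then holds 47.5 % of ring plus product. Dividing by one plus S gives 30.1 % for the flask. This flask estimate is rough: S is reckoned at the charge, which overstates dimer once substrate in the flask has fallen, and the chain leaves out ring's return to substrate, which overstates ring. The gap between my two estimated shares lies within 2 percentage points, so I name neither set-up.

The forecast says none, with 30.2 % for the flask and 30.8 % for the tank, “well inside the 2-point margin”.

The simulation gives 30.2 % for the flask and 30.8 % for the tank, which leaves the choice at none. With the step from ring to over-reaction product struck out, the tank gives 66.2 %. At ten times the residence time N becomes 14.0, so ring holds 6.67 % of ring plus product in the tank, and its share of everything formed, dimer counted, stands at 6.09 %.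

The numbers stand for no real mixture; no experiment stands behind them.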